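The route rests on cutting both pyrrole rings at N1–C2 and C3–C3a. Each 3-(1,1-dimethylallyl)indole is attached to the carbon framework only through C5, para to N1, so the benzo rings can be carried as 4-amino-3-bromophenyl groups and both heterocycles made last from 3,3-dimethylpent-4-enal. One palladium-catalysed operation then forms four bonds, closes two rings and installs both tert-prenyl groups without protecting groups. Its precursor 10 is a (1R,2R)-2-aryl-1,4-dimethylcyclohex-3-ene bearing an (E)-2-arylethenyl group on C1, both aryls being 4-amino-3-bromophenyl; it comes from an enantioselective Diels–Alder reaction and a Heck coupling, with the bromines brought in by the building blocks.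

Key step: step 8

Remark on the structure: the ring alkene of the target is C3=C4, directly beside the aryl-bearing C2 (the pattern of a 1-aryl-3-methylbutadiene/methacrolein cycloadduct), so precursor 10 is a 2-aryl-1,4-dimethylcyclohex-3-en-1-yl compound and not a 6-aryl isomer; C1 and C2 are both R in 10 and 14.

Assumption: the cationic oxazaborolidine Diels–Alder follows the accepted model for 2-substituted acroleins, under which the (S)-catalyst gives the (1S,2S)-aldehyde 6; the (R)-catalyst is equally available should the sense prove opposite.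

Remark: 1 and 9 are taken as catalogue compounds.

Step 1
Reactants: 1 3-bromo-4-nitrobenzaldehyde; 2 1-(triphenyl-λ5-phosphanylidene)propan-2-one
Product: 3 (E)-4-(3-bromo-4-nitrophenyl)but-3-en-2-one
Conditions: toluene, 80 °C
Reagents that add atoms: none
Why: Wittig olefination with a carbonyl-stabilised ylide is E-selective and leaves the nitro group and the aryl bromide untouched.

Step 2
Reactants: 3 (E)-4-(3-bromo-4-nitrophenyl)but-3-en-2-one
Product: 4 2-bromo-4-[(1E)-3-methylbuta-1,3-dien-1-yl]-1-nitrobenzene
Conditions: Ph3PCH3Br, KOtBu (slight deficit), THF, 0 °C → rt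
Reagents that add atoms: methyltriphenylphosphonium bromide, C[P+](c1ccccc1)(c1ccccc1)c1ccccc1.[Br-]
Why: Wittig methylenation of the enone carbonyl by the pre-formed ylide (1,2-addition) should give the 1-aryl-3-methylbuta-1,3-diene with the E styrene bond retained, the usual way from benzalacetones to such dienes.

Step 3
Reactants: 4 2-bromo-4-[(1E)-3-methylbuta-1,3-dien-1-yl]-1-nitrobenzene; 5 methacrolein
Product: 6 (1S,2S)-2-(3-bromo-4-nitrophenyl)-1,4-dimethylcyclohex-3-ene-1-carbaldehyde
Conditions: (S)-o-tolyl-CBS oxazaborolidine·HNTf2 (20 mol %), CH2Cl2, −40 °C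
Reagents that add atoms: none
Why: Catalytic enantioselective Diels–Alder reaction of a 2-substituted acrolein under a cationic oxazaborolidine Lewis acid: the aryl group on C1 and the methyl on C3 of the diene both direct the aryl-bearing terminus onto Cα of methacrolein, the acyclic diene should react through the carbonyl-endo transition state that puts CHO cis to the aryl group, and the (S)-catalyst, holding the s-trans enal by B–O coordination and a formyl C–H···O contact above one of its phenyl rings, leaves the Re face of Cα open, which sets C1 and C2 together as 1S,2S.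

Step 4
Reactants: 6 (1S,2S)-2-(3-bromo-4-nitrophenyl)-1,4-dimethylcyclohex-3-ene-1-carbaldehyde
Product: 7 (1S,2S)-2-(4-amino-3-bromophenyl)-1,4-dimethylcyclohex-3-ene-1-carbaldehyde
Conditions: Fe powder, NH4Cl, EtOH/H2O, 70 °C
Reagents that add atoms: none
Why: Béchamp-type iron reduction converts ArNO2 into ArNH2 without touching the hindered aldehyde, the C–Br bond or the alkene, and it removes the nitro group before any basic step, so the benzylic, allylic C2–H is no longer acidic and C2 cannot epimerise.

Step 5
Reactants: 7 (1S,2S)-2-(4-amino-3-bromophenyl)-1,4-dimethylcyclohex-3-ene-1-carbaldehyde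
Product: 8 2-bromo-4-[(1R,6R)-6-ethenyl-3,6-dimethylcyclohex-2-en-1-yl]aniline
Conditions: Ph3PCH3Br, KOtBu, THF, 0 °C → rt
Reagents that add atoms: methyltriphenylphosphonium bromide, C[P+](c1ccccc1)(c1ccccc1)c1ccccc1.[Br-]
Why: Wittig methylenation of a non-enolisable α-quaternary aldehyde, in which the ylide is too weak a base for the aniline N–H or the now unactivated C2–H, so both stereocentres pass unchanged (the descriptors become R,R only because vinyl replaces CHO).

Step 6
Reactants: 8 2-bromo-4-[(1R,6R)-6-ethenyl-3,6-dimethylcyclohex-2-en-1-yl]aniline; 9 2-bromo-4-iodoaniline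
Product: 10 2-bromo-4-[(E)-2-[(1R,2R)-2-(4-amino-3-bromophenyl)-1,4-dimethylcyclohex-3-en-1-yl]ethenyl]aniline
Conditions: Pd(OAc)2 (10 mol %), n-Bu4NCl, NaHCO3, DMF, 85 °C
Reagents that add atoms: none
Why: Mizoroki–Heck coupling under ligand-free phase-transfer conditions: palladium should insert only into the C–I bond (the electron-rich C–Br bonds ortho to NH2 are inert without a phosphine), the aryl group adds to the terminal CH2, and syn β-hydride elimination, possible only toward the benzylic hydrogen because C1 is quaternary, gives the (E)-alkene with no double-bond migration.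

Step 7
Reactants: 11 methyl 3,3-dimethylpent-4-enoate
Product: 12 3,3-dimethylpent-4-enal
Conditions: DIBAL-H (1.05 equiv), CH2Cl2, −78 °C; aq. Rochelle salt
Reagents that add atoms: none
Why: Partial reduction of a methyl ester with DIBAL-H at −78 °C should stop at the aldehyde oxidation level; the volatile aldehyde is carried on as a solution.

Step 8
Reactants: 10 2-bromo-4-[(E)-2-[(1R,2R)-2-(4-amino-3-bromophenyl)-1,4-dimethylcyclohex-3-en-1-yl]ethenyl]aniline; 12 3,3-dimethylpent-4-enal (about 5 equiv)
Product: 14 3-(2-methylbut-3-en-2-yl)-5-[(E)-2-[(1R,2R)-1,4-dimethyl-2-[3-(2-methylbut-3-en-2-yl)-1H-indol-5-yl]cyclohex-3-en-1-yl]ethenyl]-1H-indole (target), via bis(N-aryl enamine) 13 (not isolated)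
Conditions: Pd(OAc)2 (10 mol %), XPhos (20 mol %), KOAc, DMA, 100 °C
Reagents that add atoms: none
Why: Each NH2 group condenses with 12 to an N-aryl imine/enamine (N1–C2); Pd(0)/XPhos then inserts into the neighbouring C–Br bond, the deprotonated enamine binds palladium through its β-carbon to give a six-membered aza-palladacycle, and reductive elimination forges C3–C3a, after which the 3H-indole tautomerises to the aromatic 1H-indole. The closest known reaction is the palladium-catalysed annulation of o-haloanilines with enolisable aldehydes to 3-substituted indoles, for which XPhos with acetate in DMA is the system used for o-bromoanilines. Each of the two five-membered rings is closed by the C3–C3a bond in a formally 5-endo sense, the enamine C2=C3 unit ending up inside the ring, while N1–C2 comes from the preceding intermolecular condensation. No stereocentre is formed; C1 of the cyclohexene is quaternary and its C2–H, benzylic and allylic to an electron-rich ring, is far too weakly acidic for acetate, so both centres pass through unchanged. The step needs regioselectivity for the 3-substituted indole, which 12 guarantees because its only α-position is one methylene next to a quaternary carbon, and chemoselectivity for ring closure over intermolecular Heck insertion, which the proximity of the enamine and the hindrance of every alkene present (two neopentyl-type vinyl groups, one styrene, one trisubstituted ring alkene) should provide. Since both rings are 2-bromoanilines with a carbon substituent para to nitrogen, their reactivity is closely matched and a single set of conditions should carry both closures.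

Compound list
1 | 3-bromo-4-nitrobenzaldehyde | O=Cc1ccc([N+](=O)[O-])c(Br)c1 | starting material
2 | 1-(triphenyl-λ5-phosphanylidene)propan-2-one | CC(=O)C=P(c1ccccc1)(c1ccccc1)c1ccccc1 | starting material
3 | (E)-4-(3-bromo-4-nitrophenyl)but-3-en-2-one | CC(=O)/C=C/c1ccc([N+](=O)[O-])c(Br)c1 | intermediate
4 | 2-bromo-4-[(1E)-3-methylbuta-1,3-dien-1-yl]-1-nitrobenzene | C=C(C)/C=C/c1ccc([N+](=O)[O-])c(Br)c1 | intermediate
5 | methacrolein (2-methylprop-2-enal) | C=C(C)C=O | starting material
6 | (1S,2S)-2-(3-bromo-4-nitrophenyl)-1,4-dimethylcyclohex-3-ene-1-carbaldehyde (CHO cis to aryl) | O=C[C@@]1(C)CCC(C)=C[C@H]1c1ccc([N+](=O)[O-])c(Br)c1 | intermediate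
7 | (1S,2S)-2-(4-amino-3-bromophenyl)-1,4-dimethylcyclohex-3-ene-1-carbaldehyde | O=C[C@@]1(C)CCC(C)=C[C@H]1c1ccc(N)c(Br)c1 | intermediate
8 | 2-bromo-4-[(1R,6R)-6-ethenyl-3,6-dimethylcyclohex-2-en-1-yl]aniline | C=C[C@@]1(C)CCC(C)=C[C@H]1c1ccc(N)c(Br)c1 | intermediate
9 | 2-bromo-4-iodoaniline | Nc1ccc(I)cc1Br | starting material
10 | 2-bromo-4-[(E)-2-[(1R,2R)-2-(4-amino-3-bromophenyl)-1,4-dimethylcyclohex-3-en-1-yl]ethenyl]aniline | Nc1ccc(/C=C/[C@@]2(C)CCC(C)=C[C@H]2c2ccc(N)c(Br)c2)cc1Br | intermediate
11 | methyl 3,3-dimethylpent-4-enoate | COC(=O)CC(C)(C)C=C | starting material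
12 | 3,3-dimethylpent-4-enal | C=CC(C)(C)CC=O | intermediate
13 | N,N′-bis[(E)-3,3-dimethylpenta-1,4-dien-1-yl] derivative of 10 (bis-enamine, in equilibrium with the bis-imine) | C=CC(C)(C)/C=C/Nc1ccc(/C=C/[C@@]2(C)CCC(C)=C[C@H]2c2ccc(N/C=C/C(C)(C)C=C)c(Br)c2)cc1Br | intermediate
14 | 3-(2-methylbut-3-en-2-yl)-5-[(E)-2-[(1R,2R)-1,4-dimethyl-2-[3-(2-methylbut-3-en-2-yl)-1H-indol-5-yl]cyclohex-3-en-1-yl]ethenyl]-1H-indole | C=CC(C)(C)c1c[nH]c2ccc(/C=C/[C@@]3(C)CCC(C)=C[C@H]3c3ccc4[nH]cc(C(C)(C)C=C)c4c3)cc12 | target

Total step count: 8. Longest linear sequence: 7 steps (steps 1–6 and 8).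

Steps most likely to fail

1. Step 8. At the temperature needed to activate two electron-rich C–Br bonds, the second ring closure may stall, the aldehyde may self-condense, intermolecular Heck insertion or N-arylation may compete, and the 1,5-diene framework is under thermal stress. The fallback sets out from 10 and returns at 14, and it changes the electrophile instead of the catalyst. Copper-catalysed aromatic halogen exchange (CuI, trans-N,N′-dimethylcyclohexane-1,2-diamine, NaI, dioxane, 110 °C) should convert 10 into 4-[(E)-2-[(1R,2R)-2-(4-amino-3-iodophenyl)-1,4-dimethylcyclohex-3-en-1-yl]ethenyl]-2-iodoaniline F1. The annulation with 12 is then run under the ligand-free amine-base protocol (Pd(OAc)2, DABCO, DMF, 85 °C), which is established for o-iodoanilines and aldehydes. Oxidative addition is no longer limiting there, and no phosphine is present to promote side reactions.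

2. Step 3. The electron-poor diene may turn over slowly on the chiral Lewis acid, and facial or endo discrimination may be insufficient. The fallback sets out from 4 (with 5) and returns at 6, and it replaces asymmetric catalysis by resolution. Cycloaddition under a simple strong Lewis acid (MeAlCl2, CH2Cl2, −78 °C) should give the cis adduct as the racemate, that is 6 together with its mirror image (1R,2R)-2-(3-bromo-4-nitrophenyl)-1,4-dimethylcyclohex-3-ene-1-carbaldehyde F2. Preparative SFC on a polysaccharide chiral stationary phase then delivers 6.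

3. Step 6. Migratory insertion into the hindered vinyl group may be slow, which would allow reduction or homocoupling of the aryl iodide, or loss of C–I over C–Br selectivity if the temperature has to be raised. The fallback sets out from 7 and returns at 10, and it replaces the Heck reaction by a cross-coupling with a defined alkenyl metal.
   - Ohira–Bestmann homologation of 7 (dimethyl (1-diazo-2-oxopropyl)phosphonate, K2CO3, MeOH, rt) should give 2-bromo-4-[(1S,6S)-6-ethynyl-3,6-dimethylcyclohex-2-en-1-yl]aniline F3.
   - Copper-catalysed syn, anti-Markovnikov hydroboration (CuCl, Xantphos, NaOtBu, B2pin2, MeOH, THF, rt) should give 2-bromo-4-[(1R,6R)-3,6-dimethyl-6-[(E)-2-(4,4,5,5-tetramethyl-1,3,2-dioxaborolan-2-yl)ethenyl]cyclohex-2-en-1-yl]aniline F4.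
   - Suzuki–Miyaura coupling of F4 with 9 at its C–I bond (Pd(dppf)Cl2, K3PO4, dioxane/H2O, 60 °C) should give 10 with the E geometry fixed by the boronate.

Further compounds
F1 | step 8 | 4-[(E)-2-[(1R,2R)-2-(4-amino-3-iodophenyl)-1,4-dimethylcyclohex-3-en-1-yl]ethenyl]-2-iodoaniline | Nc1ccc(/C=C/[C@@]2(C)CCC(C)=C[C@H]2c2ccc(N)c(I)c2)cc1I
F2 | step 3 | (1R,2R)-2-(3-bromo-4-nitrophenyl)-1,4-dimethylcyclohex-3-ene-1-carbaldehyde (enantiomer of 6) | O=C[C@]1(C)CCC(C)=C[C@@H]1c1ccc([N+](=O)[O-])c(Br)c1
F3 | step 6 | 2-bromo-4-[(1S,6S)-6-ethynyl-3,6-dimethylcyclohex-2-en-1-yl]aniline | C#C[C@@]1(C)CCC(C)=C[C@H]1c1ccc(N)c(Br)c1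
F4 | step 6 | 2-bromo-4-[(1R,6R)-3,6-dimethyl-6-[(E)-2-(4,4,5,5-tetramethyl-1,3,2-dioxaborolan-2-yl)ethenyl]cyclohex-2-en-1-yl]aniline | CC1(C)OB(/C=C/[C@@]2(C)CCC(C)=C[C@H]2c2ccc(N)c(Br)c2)OC1(C)C
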